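**Strategy.** The 14-membered ring is numbered C1 (fusion CH carrying C15), C2 (O–CH), alkenes at C3, C7 and C11, C13 (OAc) and C14. C16 is the carbonyl and C17 the exocyclic methylene. The cis-fused five-membered ring O–C2–C1–C15–C16 is then a but-3-yn-1-ol (HO–C2–C1–C15≡C17) plus one carbon, so C16 is disconnected as CO. One palladium-catalysed cyclocarbonylation forms O–C16 and C16–C15, closes the lactone and unveils C15=C17 last, so no Michael acceptor ever meets base or hydride. The precursor is the macrocyclic (1S,2S,13S)-13-acetoxy-1-ethynyl-trien-2-ol. It is assembled by Brown allylation (C13), Evans syn aldol (C1, C2) and sulfone-anion ring closure at C5–C6.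

Key step: step 23

Assumption: geranyl bromide, allylmagnesium bromide solution, (−)-Ipc2BOMe and dimethyl (1-diazo-2-oxopropyl)phosphonate are taken as commercial, and the atom numbers defined above are used for every intermediate.

Step 1
Reactants: 1 prenyl acetate
Product: 2 (E)-4-hydroxy-3-methylbut-2-enyl acetate
Conditions: SeO2 (cat.), t-BuOOH, CH2Cl2, 0 °C to rt
Reagents that add atoms: selenium dioxide O=[Se]=O; tert-butyl hydroperoxide CC(C)(C)OO
Why: Riley oxidation (ene reaction, then [2,3]-sigmatropic shift) hydroxylates only the E methyl group, which fixes the E geometry of the later C3=C4 bond.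

Step 2
Reactants: 2 (E)-4-hydroxy-3-methylbut-2-enyl acetate
Product: 4 (E)-4-chloro-3-methylbut-2-enyl acetate, via allylic mesylate 3 (not isolated)
Conditions: MsCl, 2,4,6-collidine, LiCl, DMF, 0 °C
Reagents that add atoms: lithium chloride [Li+].[Cl-]
Why: The primary allylic mesylate is displaced in situ by chloride in an SN2 reaction, without allylic transposition or loss of alkene geometry.

Step 3
Reactants: 4 (E)-4-chloro-3-methylbut-2-enyl acetate
Product: 5 (E)-4-chloro-3-methylbut-2-en-1-ol
Conditions: i-Bu2AlH, CH2Cl2, −78 °C; aq. potassium sodium tartrate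
Reagents that add atoms: none
Why: Reductive ester cleavage at low temperature frees the alcohol without any nucleophile that could displace the allylic chloride.

Step 4
Reactants: 5 (E)-4-chloro-3-methylbut-2-en-1-ol
Product: 6 (E)-4-chloro-3-methylbut-2-enal (C2–C5 fragment)
Conditions: activated MnO2, CH2Cl2, rt
Reagents that add atoms: none
Why: Heterogeneous MnO2 oxidation is selective for allylic alcohols and should stop at the enal without E/Z isomerisation.

Step 5
Reactants: 7 geranyl bromide; 8 sodium benzenesulfinate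
Product: 9 geranyl phenyl sulfone
Conditions: DMF, rt
Reagents that add atoms: sodium benzenesulfinate [Na+].[O-]S(=O)c1ccccc1
Why: SN2 S-alkylation of the sulfinate puts the sulfone on C6 as a prenyl-type allyl sulfone, the arrangement from which later hydride delivery cannot move the C7=C8 bond.

Step 6
Reactants: 9 geranyl phenyl sulfone
Product: 11 (2E,6E)-2,6-dimethyl-8-(phenylsulfonyl)octa-2,6-dienal, via allylic alcohol 10 (not isolated)
Conditions: SeO2 (cat.), t-BuOOH, CH2Cl2, 0 °C to rt; crude, activated MnO2, CH2Cl2, rt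
Reagents that add atoms: selenium dioxide O=[Se]=O; tert-butyl hydroperoxide CC(C)(C)OO
Why: Riley oxidation attacks the E methyl group of the remote, electron-richer alkene (the one next to the sulfone is deactivated), and MnO2 oxidation of the crude material converges on the E enal C13.

Step 7
Reactants: 11 (2E,6E)-2,6-dimethyl-8-(phenylsulfonyl)octa-2,6-dienal; 12 allylmagnesium bromide
Product: 14 (4S,5E,9E)-5,9-dimethyl-11-(phenylsulfonyl)undeca-1,5,9-trien-4-ol, via B-allyldiisopinocampheylborane 13 (not isolated)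
Conditions: (−)-Ipc2BOMe [(+)-α-pinene series], CH2=CHCH2MgBr, Et2O, 0 °C to rt; 11, −78 °C; NaOH, H2O2
Reagents that add atoms: allylmagnesium bromide C=CC[Mg]Br
Why: Brown asymmetric allylboration proceeds through a closed Zimmerman–Traxler chair in which the isopinocampheyl groups of this series send the allyl group (C14, C1, C15) to the Si face of the aldehyde, which sets C13 as S.

Step 8
Reactants: 14 (4S,5E,9E)-5,9-dimethyl-11-(phenylsulfonyl)undeca-1,5,9-trien-4-ol
Product: 15 C13 TBS ether of 14
Conditions: TBSCl, imidazole, DMF, rt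
Reagents that add atoms: tert-butyldimethylsilyl chloride CC(C)(C)[Si](C)(C)Cl
Why: Standard silylation gives an ether that resists the basic, hydridic and Lewis acidic steps up to step 20 and needs no strong base, which the acidic C6–H would not tolerate.

Step 9
Reactants: 15 C13 TBS ether of 14
Product: 17 (4S,5E,9E)-4-(tert-butyldimethylsilyloxy)-5,9-dimethyl-11-(phenylsulfonyl)undeca-5,9-dien-1-ol, via B-alkyl-9-BBN adduct 16 (not isolated)
Conditions: 9-BBN, THF, 0 °C to rt; NaOH, H2O2, 0 °C
Reagents that add atoms: hydrogen peroxide OO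
Why: Brown hydroboration–oxidation with the bulky 9-BBN adds anti-Markovnikov to the monosubstituted alkene only and leaves both trisubstituted alkenes alone.

Step 10
Reactants: 17 primary alcohol (C15–OH)
Product: 19 (4S,5E,9E)-4-(tert-butyldimethylsilyloxy)-5,9-dimethyl-11-(phenylsulfonyl)undeca-5,9-dienoic acid, via aldehyde 18 (not isolated)
Conditions: TEMPO (cat.), PhI(OAc)2, MeCN/H2O, rt
Reagents that add atoms: water O
Why: Oxoammonium (TEMPO) oxidation takes the primary alcohol through the aldehyde hydrate to the acid without touching alkenes, sulfone or silyl ether.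

Step 11
Reactants: 19 carboxylic acid (C15); 20 (R)-4-benzyl-2-oxazolidinone
Product: 22 N-acyl oxazolidinone of acid 19, via mixed pivalic anhydride 21 (not isolated)
Conditions: PivCl, Et3N, THF, −20 to 0 °C; LiCl, 20, rt
Reagents that add atoms: (R)-4-benzyl-2-oxazolidinone O=C1N[C@H](Cc2ccccc2)CO1
Why: N-acylation through the mixed anhydride with LiCl/Et3N avoids the lithiated auxiliary and hence any base able to deprotonate the allyl sulfone.

Step 12
Reactants: 22 N-acyl oxazolidinone; 6 (E)-4-chloro-3-methylbut-2-enal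
Product: 24 Evans syn aldol adduct (C1 R in this compound; C2 S; C13 S), via Z dibutylboron enolate 23 (not isolated)
Conditions: Bu2BOTf, i-Pr2NEt, CH2Cl2, −78 to 0 °C; 6, −78 to 0 °C; pH 7 buffer, MeOH, H2O2, 0 °C
Reagents that add atoms: (E)-4-chloro-3-methylbut-2-enal O=C/C=C(\C)CCl
Why: In the Evans syn aldol the Z boron enolate reacts through a Zimmerman–Traxler chair whose open face is dictated by the benzyl group of the R auxiliary, which sets C1 and C2 with O2 and C14 syn, the relationship of the cis-fused lactone, in the required absolute sense.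

Step 13
Reactants: 24 Evans syn aldol adduct
Product: 25 acyclic 1,3-diol (C2–OH and C15–OH; 1S,2S,13S; C5 chloride; C6 sulfone; C13 OTBS)
Conditions: LiBH4, MeOH, THF, 0 °C
Reagents that add atoms: none
Why: Reductive auxiliary removal exploits the activated exocyclic imide carbonyl, which borohydride reduces far faster at 0 °C than it displaces a primary chloride, while the E alkene keeps both alkoxides out of reach of C5.

Step 14
Reactants: 25 acyclic 1,3-diol
Product: 26 p-methoxybenzylidene acetal of 25 (all-cis 2,4,5-trisubstituted 1,3-dioxane; acetal carbon R)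
Conditions: 4-MeOC6H4CH(OMe)2, PPTS (cat.), CH2Cl2, rt
Reagents that add atoms: 4-methoxybenzaldehyde dimethyl acetal COc1ccc(cc1)C(OC)OC
Why: Acid-catalysed transacetalisation under thermodynamic control places aryl and alkenyl groups equatorial (a temporary centre, erased in step 17), masks O2 and O15 in one operation and holds C3 and C14 gauche as the ring closure needs.

Step 15
Reactants: 26 acyclic chloro sulfone acetal
Product: 27 macrocyclic C6 phenyl sulfone (both C6 epimers)
Conditions: NaN(SiMe3)2, THF, 0 °C, slow addition of 26, high dilution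
Reagents that add atoms: none
Why: Intramolecular alkylation of a sulfone-stabilised allyl anion closes the 14-membered ring by SN2 attack of C6 on the primary allylic chloride C5; C6–H is the only acidic C–H present, no oxygen leaving group sits next to the anion's γ-terminus C8, and the uncontrolled C6 centre disappears in step 16.

Step 16
Reactants: 27 macrocyclic C6 phenyl sulfone
Product: 28 macrocyclic (3E,7E,11E)-triene acetal
Conditions: PdCl2(dppp) (cat.), LiBHEt3, THF, 0 °C
Reagents that add atoms: none
Why: In this palladium-catalysed hydride desulfonylation zerovalent palladium ionises only the allylic sulfone and hydride is delivered to the less substituted terminus C6 of the C6–C8 allyl unit, which keeps C7=C8 in place and E while allylic ethers are not ionised.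

Step 17
Reactants: 28 macrocyclic triene acetal
Product: 29 macrocyclic C15 primary alcohol bearing the C2 PMB ether
Conditions: i-Bu2AlH, CH2Cl2, −78 to 0 °C; aq. potassium sodium tartrate
Reagents that add atoms: none
Why: Regioselective reductive acetal opening occurs because aluminium binds the less hindered primary oxygen O15 and hydride quenches the oxocarbenium ion, which leaves the PMB group on O2 and frees C15–OH.

Step 18
Reactants: 29 macrocyclic C15 alcohol
Product: 30 macrocyclic C15 aldehyde
Conditions: Dess–Martin periodinane, NaHCO3, CH2Cl2, 0 °C to rt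
Reagents that add atoms: none
Why: Buffered Dess–Martin oxidation stops at the aldehyde and is mild enough to leave the adjacent stereocentre C1 unchanged.

Step 19
Reactants: 30 macrocyclic C15 aldehyde; 31 dimethyl (1-diazo-2-oxopropyl)phosphonate
Product: 33 macrocyclic C1 ethynyl compound (C13 OTBS; C2 OPMB), via dimethyl diazomethylphosphonate 32 (not isolated)
Conditions: K2CO3, MeOH, 0 °C to rt
Reagents that add atoms: dimethyl (1-diazo-2-oxopropyl)phosphonate COP(=O)(OC)C(=[N+]=[N-])C(C)=O
Why: In the Ohira–Bestmann form of the Seyferth–Gilbert homologation the diazophosphonate anion adds to the aldehyde and loss of phosphate and N2 with a 1,2-hydride shift gives C15≡C17, and placing this step after steps 15 and 16 spares the alkyne from strong base, hydride and zerovalent palladium.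

Step 20
Reactants: 33 macrocyclic alkyne (C13 OTBS; C2 OPMB)
Product: 34 macrocyclic C13 alcohol
Conditions: Bu4NF, THF, rt
Reagents that add atoms: none
Why: Fluoride-driven desilylation removes the only silyl group, while the PMB ether and the terminal alkyne are inert.

Step 21
Reactants: 34 macrocyclic C13 alcohol
Product: 35 macrocyclic C13 acetate bearing the C2 PMB ether
Conditions: Ac2O, pyridine, DMAP (cat.), CH2Cl2, rt
Reagents that add atoms: acetic anhydride CC(=O)OC(C)=O
Why: DMAP-catalysed acetylation of the only free hydroxyl takes place at oxygen, so C13 keeps its S configuration.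

Step 22
Reactants: 35 macrocyclic C13 acetate PMB ether
Product: 36 (1S,2S,13S)-13-acetoxy-1-ethynyl macrocyclic (3E,7E,11E)-trien-2-ol
Conditions: DDQ, CH2Cl2/pH 7 buffer, 0 °C
Reagents that add atoms: none
Why: Oxidative PMB cleavage (hydride abstraction from the electron-rich benzylic position, then hydrolysis) is neutral, so the acetate neither migrates nor hydrolyses and the alkyne is untouched.

Step 23
Reactants: 36 (1S,2S,13S)-13-acetoxy-1-ethynyl macrocyclic trien-2-ol; 37 carbon monoxide
Product: 38 target CNP0182196.2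
Conditions: PdCl2 (cat.), SnCl2 (cat.), PPh3 (2 per Pd), CO (8 bar), dry MeCN, 65 °C
Reagents that add atoms: carbon monoxide [C-]#[O+]
Why: On divalent palladium the C2 hydroxyl attacks bound CO to make an alkoxycarbonyl–palladium bond (O–C16), the neighbouring C15≡C17 unit then adds across Pd–C16 in a syn fashion (C16–C15), and the proton released in the first event cleaves the alkenyl–palladium bond, which leaves C17 as CH2 and regenerates the catalyst. The closest known reaction type is the PdCl2/SnCl2/phosphine cyclocarbonylation of but-3-yn-1-ols and 2-ethynylcycloalkanols to fused α-methylene-γ-butyrolactones. The single ring formed, O–C2–C1–C15–C16, closes in the 5-exo-dig mode because the two-carbon tether lets C16 reach only C15. No stereocentre is created: C1, C2 and C13 are spectators and the cis fusion is inherited from the syn aldol of step 12. The step needs the alkyne to react in preference to three trisubstituted alkenes, which are too hindered to insert, and it needs the allylic C13–OAc and C2–O bonds to survive. Dry conditions and the trichlorostannate ligand secure this by holding palladium in the divalent state, and the methyl group on C12 blocks a palladium-induced 1,3-acetate shift.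

Compound list
1 | prenyl acetate | CC(C)=CCOC(C)=O | starting material
2 | (E)-4-hydroxy-3-methylbut-2-enyl acetate | CC(=O)OC/C=C(\C)CO | intermediate
3 | (E)-4-(methylsulfonyloxy)-3-methylbut-2-enyl acetate | CC(=O)OC/C=C(\C)COS(C)(=O)=O | intermediate
4 | (E)-4-chloro-3-methylbut-2-enyl acetate | CC(=O)OC/C=C(\C)CCl | intermediate
5 | (E)-4-chloro-3-methylbut-2-en-1-ol | OC/C=C(\C)CCl | intermediate
6 | (E)-4-chloro-3-methylbut-2-enal | O=C/C=C(\C)CCl | intermediate
7 | geranyl bromide | CC(C)=CCC/C(C)=C/CBr | starting material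
8 | sodium benzenesulfinate | [Na+].[O-]S(=O)c1ccccc1 | starting material
9 | geranyl phenyl sulfone | CC(C)=CCC/C(C)=C/CS(=O)(=O)c1ccccc1 | intermediate
10 | (2E,6E)-2,6-dimethyl-8-(phenylsulfonyl)octa-2,6-dien-1-ol | OC/C(C)=C/CC/C(C)=C/CS(=O)(=O)c1ccccc1 | intermediate
11 | (2E,6E)-2,6-dimethyl-8-(phenylsulfonyl)octa-2,6-dienal | O=C/C(C)=C/CC/C(C)=C/CS(=O)(=O)c1ccccc1 | intermediate
12 | allylmagnesium bromide | C=CC[Mg]Br | starting material
13 | B-allyldiisopinocampheylborane, (+)-α-pinene series | C=CCB([C@@H]1C[C@@H]2C[C@H]([C@H]1C)C2(C)C)[C@@H]1C[C@@H]2C[C@H]([C@H]1C)C2(C)C | intermediate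
14 | (4S,5E,9E)-5,9-dimethyl-11-(phenylsulfonyl)undeca-1,5,9-trien-4-ol | C=CC[C@H](O)/C(C)=C/CC/C(C)=C/CS(=O)(=O)c1ccccc1 | intermediate
15 | (4S,5E,9E)-4-(tert-butyldimethylsilyloxy)-5,9-dimethyl-11-(phenylsulfonyl)undeca-1,5,9-triene | C=CC[C@H](O[Si](C)(C)C(C)(C)C)/C(C)=C/CC/C(C)=C/CS(=O)(=O)c1ccccc1 | intermediate
16 | B-alkyl-9-BBN adduct of 15 (boron on C15) | C1CC2CCCC(C1)B2CCC[C@H](O[Si](C)(C)C(C)(C)C)/C(C)=C/CC/C(C)=C/CS(=O)(=O)c1ccccc1 | intermediate
17 | (4S,5E,9E)-4-(tert-butyldimethylsilyloxy)-5,9-dimethyl-11-(phenylsulfonyl)undeca-5,9-dien-1-ol | OCCC[C@H](O[Si](C)(C)C(C)(C)C)/C(C)=C/CC/C(C)=C/CS(=O)(=O)c1ccccc1 | intermediate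
18 | (4S,5E,9E)-4-(tert-butyldimethylsilyloxy)-5,9-dimethyl-11-(phenylsulfonyl)undeca-5,9-dienal | O=CCC[C@H](O[Si](C)(C)C(C)(C)C)/C(C)=C/CC/C(C)=C/CS(=O)(=O)c1ccccc1 | intermediate
19 | (4S,5E,9E)-4-(tert-butyldimethylsilyloxy)-5,9-dimethyl-11-(phenylsulfonyl)undeca-5,9-dienoic acid | OC(=O)CC[C@H](O[Si](C)(C)C(C)(C)C)/C(C)=C/CC/C(C)=C/CS(=O)(=O)c1ccccc1 | intermediate
20 | (R)-4-benzyl-2-oxazolidinone | O=C1N[C@H](Cc2ccccc2)CO1 | starting material
21 | mixed pivalic anhydride of acid 19 | CC(C)(C)C(=O)OC(=O)CC[C@H](O[Si](C)(C)C(C)(C)C)/C(C)=C/CC/C(C)=C/CS(=O)(=O)c1ccccc1 | intermediate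
22 | (R)-4-benzyl-3-[(4S,5E,9E)-4-(tert-butyldimethylsilyloxy)-5,9-dimethyl-11-(phenylsulfonyl)undeca-5,9-dienoyl]oxazolidin-2-one | O=C(CC[C@H](O[Si](C)(C)C(C)(C)C)/C(C)=C/CC/C(C)=C/CS(=O)(=O)c1ccccc1)N1C(=O)OC[C@H]1Cc1ccccc1 | intermediate
23 | Z dibutylboron enolate of 22 | CCCCB(CCCC)O/C(=C\C[C@H](O[Si](C)(C)C(C)(C)C)/C(C)=C/CC/C(C)=C/CS(=O)(=O)c1ccccc1)N1C(=O)OC[C@H]1Cc1ccccc1 | intermediate
24 | (R)-4-benzyl-3-[(2R,4S,5E,9E)-2-[(1S,2E)-4-chloro-1-hydroxy-3-methylbut-2-enyl]-4-(tert-butyldimethylsilyloxy)-5,9-dimethyl-11-(phenylsulfonyl)undeca-5,9-dienoyl]oxazolidin-2-one | O=C(N1C(=O)OC[C@H]1Cc1ccccc1)[C@H](C[C@H](O[Si](C)(C)C(C)(C)C)/C(C)=C/CC/C(C)=C/CS(=O)(=O)c1ccccc1)[C@@H](O)/C=C(\C)CCl | intermediate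
25 | acyclic 1,3-diol (C2–OH, C15–OH; 1S,2S,13S), C5 chloride, C6 phenyl sulfone, C13 OTBS | OC[C@H](C[C@H](O[Si](C)(C)C(C)(C)C)/C(C)=C/CC/C(C)=C/CS(=O)(=O)c1ccccc1)[C@@H](O)/C=C(\C)CCl | intermediate
26 | p-methoxybenzylidene acetal of 25 (1,3-dioxane over O2/O15, aryl, C3 and C14 all cis, acetal carbon R) | COc1ccc(cc1)[C@@H]1OC[C@H](C[C@H](O[Si](C)(C)C(C)(C)C)/C(C)=C/CC/C(C)=C/CS(=O)(=O)c2ccccc2)[C@@H](O1)/C=C(\C)CCl | intermediate
27 | 14-membered (3E,7E,11E)-triene with PhSO2 at C6 (both epimers), OTBS at C13 (S), dioxane fused at C1/C2 | COc1ccc(cc1)[C@@H]1OC[C@@H]2C[C@H](O[Si](C)(C)C(C)(C)C)/C(C)=C/CC/C(C)=C/C(S(=O)(=O)c3ccccc3)C/C(C)=C/[C@@H]2O1 | intermediate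
28 | desulfonylated 14-membered (3E,7E,11E)-triene, OTBS at C13, dioxane fused at C1/C2 | COc1ccc(cc1)[C@@H]1OC[C@@H]2C[C@H](O[Si](C)(C)C(C)(C)C)/C(C)=C/CC/C(C)=C/CC/C(C)=C/[C@@H]2O1 | intermediate
29 | macrocyclic triene with CH2OH (C15) on C1, OPMB on C2, OTBS on C13 | OC[C@@H]1C[C@H](O[Si](C)(C)C(C)(C)C)/C(C)=C/CC/C(C)=C/CC/C(C)=C/[C@@H]1OCc1ccc(OC)cc1 | intermediate
30 | macrocyclic triene with CHO (C15) on C1, OPMB on C2, OTBS on C13 | O=C[C@@H]1C[C@H](O[Si](C)(C)C(C)(C)C)/C(C)=C/CC/C(C)=C/CC/C(C)=C/[C@@H]1OCc1ccc(OC)cc1 | intermediate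
31 | dimethyl (1-diazo-2-oxopropyl)phosphonate | COP(=O)(OC)C(=[N+]=[N-])C(C)=O | starting material
32 | dimethyl (diazomethyl)phosphonate | COP(=O)(OC)C=[N+]=[N-] | intermediate
33 | macrocyclic triene with ethynyl on C1 (S), OPMB on C2 (S), OTBS on C13 (S) | C#C[C@@H]1C[C@H](O[Si](C)(C)C(C)(C)C)/C(C)=C/CC/C(C)=C/CC/C(C)=C/[C@@H]1OCc1ccc(OC)cc1 | intermediate
34 | macrocyclic triene with ethynyl on C1, OPMB on C2, OH on C13 | C#C[C@@H]1C[C@H](O)/C(C)=C/CC/C(C)=C/CC/C(C)=C/[C@@H]1OCc1ccc(OC)cc1 | intermediate
35 | macrocyclic triene with ethynyl on C1, OPMB on C2, OAc on C13 | C#C[C@@H]1C[C@H](OC(C)=O)/C(C)=C/CC/C(C)=C/CC/C(C)=C/[C@@H]1OCc1ccc(OC)cc1 | intermediate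
36 | (1S,2S,13S)-13-acetoxy-1-ethynyl macrocyclic (3E,7E,11E)-trien-2-ol | O[C@H]1/C=C(\C)CC/C=C(\C)CC/C=C(\C)[C@@H](OC(C)=O)C[C@H]1C#C | intermediate
37 | carbon monoxide | [C-]#[O+] | starting material
38 | CNP0182196.2, cis-fused α-methylene-γ-lactone (1S,2S,13S) | C=C1C(=O)O[C@H]2/C=C(\C)CC/C=C(\C)CC/C=C(\C)[C@@H](OC(C)=O)C[C@@H]12 | target

Total steps: 23. Longest linear sequence: 19 steps (steps 5–23, from geranyl bromide). The C2–C5 enal is made in parallel in steps 1–4.

Steps most likely to fail

Step 23. The catalyst may be reduced to zerovalent palladium, either by traces of water or by β-hydride loss from the C2 palladium alkoxide. That would be followed by ionisation of the allylic C13–O or C2–O bond. Insertion at the branched propargylic position may also be sluggish. The fallback fixes the regiochemistry at C15 before any CO is admitted and forms C16–C15 from a preformed alkenyl–halogen bond.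
- It sets out from 36, where hydroxyl-directed ruthenium-catalysed hydrostannation ([Cp*RuCl]4 cat., Bu3SnH, CH2Cl2, rt) should place tin on C15 to give the C15 tributylstannyl alkene F1.
- Tin–iodine exchange (I2, CH2Cl2, −78 °C), much faster than attack on the ring alkenes, gives the C15 iodo alkene F2.
- Carbonylative lactonisation (PdCl2(PPh3)2 cat., CO 1 atm, Et3N, THF, rt) runs by oxidative addition into C–I, CO insertion and capture of the acyl–palladium by O2, and comes back to the route at 38.

Step 15. Intermolecular alkylation may overtake ring closure, the ambident anion may attack through its γ-carbon C8, or the base may cause loss of HCl. The fallback gives up both the preformed carbanion and the halide.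
- It sets out from 26, where acetate displacement (CsOAc, DMF, rt) gives the C5 allylic acetate F3.
- Methanolysis (K2CO3, MeOH, 0 °C) gives the C5 allylic alcohol F4.
- A Mitsunobu-type dehydrative C-alkylation follows (slow addition to Bu3P=CHCN, toluene, 110 °C). The phosphorane activates the C5 oxygen and its conjugate base removes the C6 proton only within the same ion pair, so the C5–C6 bond closes under neutral conditions. This comes back to the route at 27.

Step 19. Methoxide-mediated enolisation of the aldehyde may cause epimerisation at C1 or β-elimination of the C2 alkoxy group before homologation is complete. The fallback is the Corey–Fuchs sequence, which never exposes the aldehyde to base.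
- It sets out from 30, where dibromomethylenation (CBr4, PPh3, Et3N, CH2Cl2, 0 °C) gives the 1,1-dibromoalkene F5.
- n-BuLi (THF, −78 °C) induces bromine–lithium exchange and Fritsch–Buttenberg–Wiechell rearrangement. Aqueous quench comes back to the route at 33.

Further compounds
F1 | step 23 | C15 tributylstannyl alkene of 36 (2-stannyl-1-alkene, C2–OH free, C13 OAc) | C=C([Sn](CCCC)(CCCC)CCCC)[C@@H]1C[C@H](OC(C)=O)/C(C)=C/CC/C(C)=C/CC/C(C)=C/[C@@H]1O
F2 | step 23 | C15 iodo alkene (2-iodo-1-alkene, C2–OH free, C13 OAc) | C=C(I)[C@@H]1C[C@H](OC(C)=O)/C(C)=C/CC/C(C)=C/CC/C(C)=C/[C@@H]1O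
F3 | step 15 | C5 allylic acetate corresponding to 26 | COc1ccc(cc1)[C@@H]1OC[C@H](C[C@H](O[Si](C)(C)C(C)(C)C)/C(C)=C/CC/C(C)=C/CS(=O)(=O)c2ccccc2)[C@@H](O1)/C=C(\C)COC(C)=O
F4 | step 15 | C5 allylic alcohol corresponding to 26 | COc1ccc(cc1)[C@@H]1OC[C@H](C[C@H](O[Si](C)(C)C(C)(C)C)/C(C)=C/CC/C(C)=C/CS(=O)(=O)c2ccccc2)[C@@H](O1)/C=C(\C)CO
F5 | step 19 | 1,1-dibromoalkene from aldehyde 30 | BrC(Br)=C[C@@H]1C[C@H](O[Si](C)(C)C(C)(C)C)/C(C)=C/CC/C(C)=C/CC/C(C)=C/[C@@H]1OCc1ccc(OC)cc1
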